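**Plan**

- Cuts, in retrosynthetic order: the C19–O tiglate ester; C14–C15 (olefination at C13) and C8=C17; C4–C18 and C3–C4 (ring A); C9–C11 and C1–C10 (key step); the C8 carbonyl oxygen and C4–C5 (Claisen).
- Enabling feature: ring B has one functional carbon, C8, lying between C9 (which bears the chain C11–C12–C13–C16 with an oxygenated C13 reachable from a methyl ketone) and quaternary C10. This is the pattern of a 3-methylcyclohex-2-enone substituted at its β-carbon (C10) and α-carbon (C9).
- Forward order: ring B is present from 2-methylcyclohexenone. The C4/C19 arm is attached at C5 and C8 is oxidised. One flask then adds allyl (C1–C3) to C10 and butenone (C11–C13, C16) to C9 without closing a ring. Ring A closes at C3–C4, followed by C18, C17, C14–C15 and the tiglate.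
- Stereochemistry: C5 comes from a catalyst-controlled ketone reduction relayed by a suprafacial Claisen shift. C10 and C9 come from C5 in the key step. C4 comes from equatorial methylation opposite the C10 methyl. C13 comes from the tartrate in a Sharpless epoxidation.

Key step: step 4

Remark: labdane numbering is used for every intermediate and β means the face of the C10 methyl group. The target SMILES is read as the 5α-H, 9α-H, 10β-methyl, (13R) compound whose tigloyloxymethyl group is the axial 4β substituent (C19).

**Route**

Step 1
Reactants: 1 2-methylcyclohex-2-en-1-one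
Product: 2 (S)-2-methylcyclohex-2-en-1-ol
Conditions: (R)-2-methyl-CBS-oxazaborolidine (10 mol%), BH3·SMe2, THF, −20 °C; MeOH quench
Reagents that add atoms: none
Why: Corey–Bakshi–Shibata reduction, in which the substituted alkene arm of the enone acts as the large group, so the (R)-catalyst should deliver hydride to the face that gives the (S)-allylic alcohol by 1,2-reduction.

Step 2
Reactants: 2 (S)-2-methylcyclohex-2-en-1-ol; 3 trimethyl orthoacetate
Product: 5 methyl (S)-2-(2-methylcyclohex-2-en-1-yl)acetate, via ketene acetal 4 (not isolated)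
Conditions: 3 (excess), EtCO2H (cat.), xylene, 135 °C, removal of MeOH
Reagents that add atoms: none
Why: Johnson–Claisen rearrangement, whose [3,3] shift is suprafacial on the ring, so the carbinol stereocentre of 2 is relayed to the new C4–C5 bond (C5, S) while the double bond moves to C9=C10.

Step 3
Reactants: 5 methyl (S)-2-(2-methylcyclohex-2-en-1-yl)acetate
Product: 6 methyl (S)-2-(2-methyl-4-oxocyclohex-2-en-1-yl)acetate
Conditions: Rh2(caprolactamate)4 (1 mol%), t-BuOOH (70% aq.), K2CO3, CH2Cl2, rt
Reagents that add atoms: tert-butyl hydroperoxide, CC(C)(C)OO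
Why: Radical allylic C–H oxidation, in which hydrogen is taken from the ring methylene next to the vinylic CH (C8) and not from the hindered tertiary C5–H, giving the conjugated enone as in the conversion of 1-methylcyclohexenes into 3-methylcyclohexenones and leaving C5 untouched.

Step 4
Reactants: 6 methyl (S)-2-(2-methyl-4-oxocyclohex-2-en-1-yl)acetate; 7 allyltrimethylsilane; 8 methyl vinyl ketone
Product: 10 methyl 2-[(1S,2S,3R)-2-allyl-2-methyl-4-oxo-3-(3-oxobutyl)cyclohexyl]acetate, via trichlorotitanium enolate 9 (not isolated)
Conditions: TiCl4 (1.2 equiv), CH2Cl2, −78 °C, then 7; then 8 (2 equiv) and further TiCl4 (1 equiv), −78 → −40 °C; aq. NaHCO3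
Reagents that add atoms: none
Why: Proposed new method: TiCl4 binds the enone carbonyl of 6 and the allylsilane attacks the β-carbon C10 with loss of Me3SiCl, leaving the trichlorotitanium enolate 9 with its C8=C9 double bond fixed in place; 9 then adds through C9 to Lewis-acid-activated methyl vinyl ketone, so C1–C10 and C9–C11 form in one flask and no ring closes. The closest known reactions are the Hosomi–Sakurai conjugate allylation of β-methylcyclohexenones with capture of the titanium enolate by aldehydes or acetals, and Michael additions of chlorotitanium enolates and of silyl enol ethers (Mukaiyama–Michael) to vinyl ketones; only the enone as third component is new. C10 is controlled by C5: the acetate arm sits pseudoaxial in the half-chair to avoid A1,2 strain with the C10 methyl, and the stereoelectronically preferred axial attack then occurs on the opposite face, placing the allyl group trans to the arm, which is the later trans ring fusion. C9 is controlled by the new quaternary centre, the acceptor approaching antiparallel to the axial allyl group; this is also the equatorial, more stable arrangement, so any C9 epimer is corrected by enolisation at the latest in step 10. The step needs 1,4- rather than 1,2-allylation (secured by the TiCl4/allylsilane pair), reaction at C9 rather than C7 (secured because the enolate is formed regiospecifically and cannot equilibrate in the aprotic medium at low temperature) and a single Michael addition (favoured by low temperature and the hindered adduct).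

Step 5
Reactants: 10 methyl 2-[(1S,2S,3R)-2-allyl-2-methyl-4-oxo-3-(3-oxobutyl)cyclohexyl]acetate
Product: 11 bis(ethylene ketal) of 10 (dioxolanes at C8 and C13)
Conditions: Me3SiOCH2CH2OSiMe3, Me3SiOTf (cat.), CH2Cl2, −78 → −20 °C; pyridine quench
Reagents that add atoms: 1,2-bis(trimethylsilyloxy)ethane, C[Si](C)(C)OCCO[Si](C)(C)C
Why: Silyl triflate-catalysed ketalisation under aprotic conditions masks both ketones at low temperature, avoiding the aldol cyclisation to which a 1,5-diketone is prone and leaving the ester and the alkene untouched.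

Step 6
Reactants: 11 bis(ethylene ketal) of 10
Product: 13 3-hydroxypropyl bis-ketal ester (C3–OH), via B-alkyl-9-BBN adduct 12 (not isolated)
Conditions: 9-BBN, THF, 0 °C → rt; then NaBO3·4H2O, H2O, rt
Reagents that add atoms: sodium perborate tetrahydrate, [Na+].[O-]B1OO1.O.O.O.O
Why: Hydroboration–oxidation places boron on the terminal carbon of the monosubstituted alkene (anti-Markovnikov), and the mild perborate oxidation gives the primary alcohol without harming the ester or the ketals.

Step 7
Reactants: 13 3-hydroxypropyl bis-ketal ester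
Product: 14 3-iodopropyl bis-ketal ester (C3–I)
Conditions: PPh3, I2, imidazole, CH2Cl2, 0 °C → rt
Reagents that add atoms: iodine, II
Why: Appel iodination, in which iodide displaces the alkoxyphosphonium group at the unhindered primary carbon while the imidazole buffer keeps the ketals intact.

Step 8
Reactants: 14 3-iodopropyl bis-ketal ester
Product: 16 ring-closed bis-ketal decalin ester lacking the C4 methyl (drawn as the equatorial ester), via lithium ester enolate 15 (not isolated)
Conditions: LiN(i-Pr)2, THF, −78 °C; DMPU, −78 → 0 °C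
Reagents that add atoms: none
Why: Intramolecular ester enolate alkylation, a 6-exo-tet displacement of the primary iodide at C3 by the C4 enolate that closes ring A as a trans-decalin because C1 and C4 are trans on ring B; the C4 configuration formed here is erased in step 9.

Step 9
Reactants: 16 ring-closed bis-ketal decalin ester
Product: 18 methyl 8,8:13,13-bis(ethylenedioxy)-14,15,17-trinorlabdan-19-oate, via lithium ester enolate 17 (not isolated)
Conditions: LiN(i-Pr)2, THF, −78 → 0 °C; MeI, DMPU, −78 → 0 °C
Reagents that add atoms: iodomethane, CI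
Why: Ester enolate alkylation, in which the exocyclic enolate is methylated on its equatorial α face because the axial β face is screened by the 1,3-diaxial C10 methyl, leaving the ester axial (C19) and the new methyl equatorial (C18), as is usual for 10-methyldecalin-4-carboxylates.

Step 10
Reactants: 18 methyl 8,8:13,13-bis(ethylenedioxy)-14,15,17-trinorlabdan-19-oate
Product: 19 methyl 8,13-dioxo-14,15,17-trinorlabdan-19-oate
Conditions: 1 M HCl, THF, rt
Reagents that add atoms: water, O
Why: Mild acid hydrolysis of both dioxolanes returns the two ketones, and enolisation of the C8 ketone lets C9 settle with its side chain equatorial (9α-H) on the trans-decalin.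

Step 11
Reactants: 19 methyl 8,13-dioxo-14,15,17-trinorlabdan-19-oate; 20 triethyl phosphonoacetate
Product: 21 15-ethyl 19-methyl (13E)-8-oxo-17-norlabd-13-ene-15,19-dioate
Conditions: 20, NaH, THF, 0 → 40 °C
Reagents that add atoms: none
Why: Horner–Wadsworth–Emmons olefination, in which the stabilised phosphonate anion reacts with the unhindered methyl ketone and not with the C8 ketone flanked by branched C9, and should give mainly the E enoate (the Z isomer to be removed by chromatography).

Step 12
Reactants: 21 15-ethyl 19-methyl (13E)-8-oxo-17-norlabd-13-ene-15,19-dioate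
Product: 22 15-ethyl 19-methyl (13E)-labda-8(17),13-diene-15,19-dioate
Conditions: Zn, CH2Br2, TiCl4, THF/CH2Cl2, 0 °C → rt
Reagents that add atoms: dibromomethane, BrCBr
Why: Takai–Lombardo methylenation, whose non-basic zinc–titanium methylene reagent converts hindered enolisable ketones into methylene compounds without attacking esters and without epimerising C9.

Step 13
Reactants: 22 15-ethyl 19-methyl (13E)-labda-8(17),13-diene-15,19-dioate
Product: 23 methyl (13E)-15-hydroxylabda-8(17),13-dien-19-oate
Conditions: i-Bu2AlH (2.2 equiv), CH2Cl2, −78 °C; aq. potassium sodium tartrate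
Reagents that add atoms: none
Why: Chemoselective hydride reduction, in which the exposed conjugated ethyl ester is reduced to the allylic alcohol by 1,2-addition at −78 °C while the axial C19 methyl ester on quaternary C4, screened by the 1,3-diaxial C10 methyl, should react far more slowly.

Step 14
Reactants: 23 methyl (13E)-15-hydroxylabda-8(17),13-dien-19-oate
Product: 24 methyl (13R,14R)-13,14-epoxy-15-hydroxylabd-8(17)-en-19-oate
Conditions: Ti(Oi-Pr)4 (10 mol%), D-(−)-diethyl tartrate (12 mol%), t-BuOOH (in decane), 4 Å molecular sieves, CH2Cl2, −20 °C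
Reagents that add atoms: tert-butyl hydroperoxide, CC(C)(C)OO
Why: Sharpless asymmetric epoxidation, which touches only the allylic alcohol and under reagent control with the D-tartrate should give the (13R,14R)-epoxide, the same sense in which geraniol gives its (2R,3R)-epoxide, the distant ring stereocentres having no influence.

Step 15
Reactants: 24 methyl (13R,14R)-13,14-epoxy-15-hydroxylabd-8(17)-en-19-oate
Product: 25 methyl (13R,14S)-13,14-epoxy-15-iodolabd-8(17)-en-19-oate
Conditions: PPh3, I2, imidazole, THF, 0 °C
Reagents that add atoms: iodine, II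
Why: Appel iodination of the primary epoxy alcohol, in which the epoxide survives the buffered conditions and the spatial arrangement at C13 and C14 is unchanged (the C14 descriptor changes only through the priority of iodine).

Step 16
Reactants: 25 methyl (13R,14S)-13,14-epoxy-15-iodolabd-8(17)-en-19-oate
Product: 26 methyl (13R)-13-hydroxylabda-8(17),14-dien-19-oate
Conditions: Zn dust, AcOH, EtOH, rt
Reagents that add atoms: none
Why: Reductive β-elimination, in which zinc inserts into the C–I bond and the organozinc opens the adjacent epoxide to form the C14=C15 vinyl group, leaving the C13–O bond and with it the (13R) configuration untouched.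

Step 17
Reactants: 26 methyl (13R)-13-hydroxylabda-8(17),14-dien-19-oate
Product: 27 (13R)-labda-8(17),14-diene-13,19-diol
Conditions: LiAlH4, THF, 0 → 50 °C
Reagents that add atoms: none
Why: Hydride reduction of the hindered axial ester to the neopentyl primary alcohol by the small, strong reductant LiAlH4, the tertiary alkoxide and the unactivated alkenes being inert.

Step 18
Reactants: 27 (13R)-labda-8(17),14-diene-13,19-diol; 28 tigloyl chloride
Product: 29 (13R)-13-hydroxylabda-8(17),14-dien-19-yl tiglate (target)
Conditions: 28, pyridine, DMAP (cat.), CH2Cl2, 0 °C → rt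
Reagents that add atoms: none
Why: Acylation under nucleophilic catalysis, in which only the primary C19 hydroxyl reacts because the tertiary allylic C13 hydroxyl is too hindered, and pyridine as the base avoids vinylketene formation so the E geometry of the tiglate is kept.

**Compound list**

1 | 2-methylcyclohex-2-en-1-one | CC1=CCCCC1=O | starting material
2 | (S)-2-methylcyclohex-2-en-1-ol | O[C@H]1CCCC=C1C | intermediate
3 | trimethyl orthoacetate | COC(C)(OC)OC | starting material
4 | (S)-1-methoxyvinyl 2-methylcyclohex-2-en-1-yl ether (ketene acetal) | C=C(OC)O[C@H]1CCCC=C1C | intermediate (not isolated)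
5 | methyl (S)-2-(2-methylcyclohex-2-en-1-yl)acetate | COC(=O)C[C@@H]1CCCC=C1C | intermediate
6 | methyl (S)-2-(2-methyl-4-oxocyclohex-2-en-1-yl)acetate | COC(=O)C[C@@H]1CCC(=O)C=C1C | intermediate
7 | allyltrimethylsilane | C=CC[Si](C)(C)C | starting material
8 | methyl vinyl ketone | CC(=O)C=C | starting material
9 | trichlorotitanium enolate (C8–O–TiCl3, C8=C9; C10 allyl trans to the C5 arm) | COC(=O)C[C@@H]1CCC(O[Ti](Cl)(Cl)Cl)=C[C@@]1(C)CC=C | intermediate (not isolated)
10 | methyl 2-[(1S,2S,3R)-2-allyl-2-methyl-4-oxo-3-(3-oxobutyl)cyclohexyl]acetate | CC(=O)CC[C@H]1C(=O)CC[C@@H](CC(=O)OC)[C@]1(C)CC=C | intermediate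
11 | bis(ethylene ketal) of 10 (dioxolanes at C8 and C13) | CC1(OCCO1)CC[C@H]2C3(OCCO3)CC[C@@H](CC(=O)OC)[C@]2(C)CC=C | intermediate
12 | B-alkyl-9-BBN adduct of 11 (boron on C3) | CC1(OCCO1)CC[C@H]2C3(OCCO3)CC[C@@H](CC(=O)OC)[C@]2(C)CCCB4C5CCCC4CCC5 | intermediate (not isolated)
13 | 3-hydroxypropyl bis-ketal ester (C3–OH) | CC1(OCCO1)CC[C@H]2C3(OCCO3)CC[C@@H](CC(=O)OC)[C@]2(C)CCCO | intermediate
14 | 3-iodopropyl bis-ketal ester (C3–I) | CC1(OCCO1)CC[C@H]2C3(OCCO3)CC[C@@H](CC(=O)OC)[C@]2(C)CCCI | intermediate
15 | lithium ester enolate of 14 (C4 enolate) | CC1(OCCO1)CC[C@H]2C3(OCCO3)CC[C@@H](C=C(O[Li])OC)[C@]2(C)CCCI | intermediate (not isolated)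
16 | methyl 8,8:13,13-bis(ethylenedioxy)-14,15,17,19-tetranorlabdan-18-oate (equatorial ester drawn; the C4 epimer serves equally) | CC1(OCCO1)CC[C@H]2C3(OCCO3)CC[C@H]4[C@H](C(=O)OC)CCC[C@]24C | intermediate
17 | lithium ester enolate of 16 (exocyclic at C4) | CC1(OCCO1)CC[C@H]2C3(OCCO3)CC[C@H]4C(=C(O[Li])OC)CCC[C@]24C | intermediate (not isolated)
18 | methyl 8,8:13,13-bis(ethylenedioxy)-14,15,17-trinorlabdan-19-oate | CC1(OCCO1)CC[C@H]2C3(OCCO3)CC[C@H]4[C@@](C)(C(=O)OC)CCC[C@]24C | intermediate
19 | methyl 8,13-dioxo-14,15,17-trinorlabdan-19-oate | CC(=O)CC[C@H]1C(=O)CC[C@H]2[C@@](C)(C(=O)OC)CCC[C@]12C | intermediate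
20 | triethyl phosphonoacetate | CCOC(=O)CP(=O)(OCC)OCC | starting material
21 | 15-ethyl 19-methyl (13E)-8-oxo-17-norlabd-13-ene-15,19-dioate | CCOC(=O)/C=C(\C)CC[C@H]1C(=O)CC[C@H]2[C@@](C)(C(=O)OC)CCC[C@]12C | intermediate
22 | 15-ethyl 19-methyl (13E)-labda-8(17),13-diene-15,19-dioate | CCOC(=O)/C=C(\C)CC[C@H]1C(=C)CC[C@H]2[C@@](C)(C(=O)OC)CCC[C@]12C | intermediate
23 | methyl (13E)-15-hydroxylabda-8(17),13-dien-19-oate | OC/C=C(\C)CC[C@H]1C(=C)CC[C@H]2[C@@](C)(C(=O)OC)CCC[C@]12C | intermediate
24 | methyl (13R,14R)-13,14-epoxy-15-hydroxylabd-8(17)-en-19-oate | OC[C@H]1O[C@]1(C)CC[C@H]2C(=C)CC[C@H]3[C@@](C)(C(=O)OC)CCC[C@]23C | intermediate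
25 | methyl (13R,14S)-13,14-epoxy-15-iodolabd-8(17)-en-19-oate | IC[C@H]1O[C@]1(C)CC[C@H]2C(=C)CC[C@H]3[C@@](C)(C(=O)OC)CCC[C@]23C | intermediate
26 | methyl (13R)-13-hydroxylabda-8(17),14-dien-19-oate | C=C[C@](C)(O)CC[C@H]1C(=C)CC[C@H]2[C@@](C)(C(=O)OC)CCC[C@]12C | intermediate
27 | (13R)-labda-8(17),14-diene-13,19-diol | C=C[C@](C)(O)CC[C@H]1C(=C)CC[C@H]2[C@@](C)(CO)CCC[C@]12C | intermediate
28 | tigloyl chloride ((E)-2-methylbut-2-enoyl chloride) | ClC(=O)/C(C)=C/C | starting material
29 | (13R)-13-hydroxylabda-8(17),14-dien-19-yl (E)-2-methylbut-2-enoate | C=C[C@](C)(O)CC[C@H]1C(=C)CC[C@H]2[C@@](C)(COC(=O)/C(C)=C/C)CCC[C@]12C | target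

**Totals and risks**

Total step count: 18. Longest linear sequence: 18 steps (from 1).

Steps most likely to fail:

Step 4 (proposed new method). The titanium enolate 9 may be protonated or may not add to the enone, or methyl vinyl ketone may polymerise under the Lewis acid, so that only simple conjugate allylation is seen. The fallback makes the same two bonds by two known operations. Setting out from 6, conjugate allylation with an allylcopper reagent in the presence of Me3SiCl (allylmagnesium bromide, CuBr·SMe2, Me3SiCl, THF, −78 °C) should add anti to the C5 arm and trap the enolate regiospecifically as the trimethylsilyl enol ether F1. After isolation, Mukaiyama–Michael addition of F1 to 8 (TiCl4/Ti(Oi-Pr)4, CH2Cl2, −78 °C) gives 10, where the route is rejoined.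

Step 11. Olefination of a methyl ketone may discriminate poorly between the E and Z geometries, so that much material is lost as the Z enoate. The fallback uses the Z isomer instead of discarding it. Setting out from 19, the mixture of 21 and the Z enoate F2 is carried through the methylenation, giving the Z diene diester F3 beside 22. The i-Bu2AlH reduction then gives the Z allylic alcohol F4 beside 23, and the two allylic alcohols are separated. F4 is epoxidised under the same titanium tartrate conditions but with L-(+)-diethyl tartrate, which for the Z geometry again makes C13 R (as nerol-type alcohols are known to behave) and gives the (13R,14S)-epoxy alcohol F5. Appel iodination to the epoxy iodide F6 and zinc reduction remove the C14 stereocentre and give 26, where both branches meet.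

Step 13. The reduction may not stop cleanly at the mono-alcohol, with partial attack on the C19 ester giving mixtures. The fallback removes the need to discriminate between the esters. Setting out from 22, both esters are reduced on purpose (LiAlH4, THF) to the 15,19-diol F7. The allylic hydroxyl alone is oxidised with MnO2 to the hydroxy enal F8, and the remaining C19 hydroxyl is acylated with 28 (pyridine, DMAP) to the enal tiglate F9. Luche reduction (NaBH4, CeCl3·7H2O, MeOH) returns the allylic alcohol F10 without touching the tiglate. Sharpless epoxidation with D-(−)-diethyl tartrate gives the epoxy alcohol F11, Appel iodination gives the epoxy iodide F12, and zinc in acetic acid/ethanol then gives the target 29 directly.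

**Further compounds**

F1 | step 4 | trimethylsilyl enol ether of the 3-allyl-3-methyl ketone (C8–OSiMe3, C8=C9) | COC(=O)C[C@@H]1CCC(O[Si](C)(C)C)=C[C@@]1(C)CC=C
F2 | step 11 | 15-ethyl 19-methyl (13Z)-8-oxo-17-norlabd-13-ene-15,19-dioate | CCOC(=O)/C=C(/C)CC[C@H]1C(=O)CC[C@H]2[C@@](C)(C(=O)OC)CCC[C@]12C
F3 | step 11 | 15-ethyl 19-methyl (13Z)-labda-8(17),13-diene-15,19-dioate | CCOC(=O)/C=C(/C)CC[C@H]1C(=C)CC[C@H]2[C@@](C)(C(=O)OC)CCC[C@]12C
F4 | step 11 | methyl (13Z)-15-hydroxylabda-8(17),13-dien-19-oate | OC/C=C(/C)CC[C@H]1C(=C)CC[C@H]2[C@@](C)(C(=O)OC)CCC[C@]12C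
F5 | step 11 | methyl (13R,14S)-13,14-epoxy-15-hydroxylabd-8(17)-en-19-oate | OC[C@@H]1O[C@]1(C)CC[C@H]2C(=C)CC[C@H]3[C@@](C)(C(=O)OC)CCC[C@]23C
F6 | step 11 | methyl (13R,14R)-13,14-epoxy-15-iodolabd-8(17)-en-19-oate | IC[C@@H]1O[C@]1(C)CC[C@H]2C(=C)CC[C@H]3[C@@](C)(C(=O)OC)CCC[C@]23C
F7 | step 13 | (13E)-labda-8(17),13-diene-15,19-diol | OC/C=C(\C)CC[C@H]1C(=C)CC[C@H]2[C@@](C)(CO)CCC[C@]12C
F8 | step 13 | (13E)-19-hydroxylabda-8(17),13-dien-15-al | O=C/C=C(\C)CC[C@H]1C(=C)CC[C@H]2[C@@](C)(CO)CCC[C@]12C
F9 | step 13 | (13E)-15-oxolabda-8(17),13-dien-19-yl tiglate | O=C/C=C(\C)CC[C@H]1C(=C)CC[C@H]2[C@@](C)(COC(=O)/C(C)=C/C)CCC[C@]12C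
F10 | step 13 | (13E)-15-hydroxylabda-8(17),13-dien-19-yl tiglate | OC/C=C(\C)CC[C@H]1C(=C)CC[C@H]2[C@@](C)(COC(=O)/C(C)=C/C)CCC[C@]12C
F11 | step 13 | (13R,14R)-13,14-epoxy-15-hydroxylabd-8(17)-en-19-yl tiglate | OC[C@H]1O[C@]1(C)CC[C@H]2C(=C)CC[C@H]3[C@@](C)(COC(=O)/C(C)=C/C)CCC[C@]23C
F12 | step 13 | (13R,14S)-13,14-epoxy-15-iodolabd-8(17)-en-19-yl tiglate | IC[C@H]1O[C@]1(C)CC[C@H]2C(=C)CC[C@H]3[C@@](C)(COC(=O)/C(C)=C/C)CCC[C@]23C
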